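Numbering is that of quinic acid: C1 is the carbinol carbon carrying carboxyl C7, C2 and C6 are CH2, C3 to C5 carry the esters. O3 and O4 are cis to 1-OH and O5 is trans.
Retrosynthesis: cut the three O-galloyl bonds. Take C7 back to an exocyclic methylene and C4 back to a ketone masked as a dimethyl ketal. Then cut the ring at C2–C3 and C6–C5 into isobutene (C2, C1, C6, C7) and 2,2-dimethoxypropanedial (C3, C4, C5).
Enabling feature: the cyclohexane ring has a latent twofold axis through C1 and C4. C3 and C5 are homochiral (both R, trans) carbinols, and each is bonded to a CH2 that ends at the same quaternary C1, so the same C–C bond-forming event can run twice.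
Forward: the only ring arises in step 3 by a double carbonyl-ene (3+3) annulation. Then come the esters at O3 and O5, C1=C7 to C1(OH)CO2Bn, unmasking and reduction of C4, the third ester and global hydrogenolysis.
Stereochemistry: C3 and C5 come from the (R)-BINOL/TiCl2(OiPr)2 catalyst in step 3. C1 and C4 are not stereogenic until step 10, where axial hydride delivery to the C4 ketone sets their cis relation.

Key step: step 3

Assumption: the (R)-BINOL/TiCl2(OiPr)2 catalyst is taken to shield the same formyl face of 3 as it does in glyoxylates (ketal carbon in the place of the ester carbon), which leads to the (R,R) series; if the sense proved opposite, (S)-BINOL would be used.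

Step 1
Reactants: 1 1,3-dihydroxyacetone dimer
Product: 2 2,2-dimethoxypropane-1,3-diol
Conditions: HC(OMe)3, TsOH·H2O (cat.), MeOH, rt
Reagents that add atoms: trimethyl orthoformate COC(OC)OC; methanol CO
Why: Acid-catalysed ketalisation with orthoformate as water scavenger cracks the dimer and traps the monomeric ketone, which blocks the future C4 against enolisation.

Step 2
Reactants: 2 2,2-dimethoxypropane-1,3-diol
Product: 3 2,2-dimethoxypropanedial
Conditions: (COCl)2, DMSO, CH2Cl2, −78 °C; Et3N, −78 °C to rt; filtration without water, short-path distillation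
Reagents that add atoms: none
Why: Double Swern oxidation of a 1,3-diol whose central carbon is quaternary, so the dialdehyde cannot enolise, and the non-aqueous work-up avoids the hydrate.

Step 3
Reactants: 3 2,2-dimethoxypropanedial (freshly distilled); 4 isobutene (2-methylpropene)
Product: 6 (1R,3R)-2,2-dimethoxy-5-methylidenecyclohexane-1,3-diol, via hydroxy aldehyde 5 (not isolated)
Conditions: (R)-BINOL (20 mol %), TiCl2(OiPr)2 (20 mol %), 4 Å MS, CH2Cl2 (0.02 M), −30 to 0 °C, 4 (1.2 equiv) added slowly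
Reagents that add atoms: none
Why: Proposed new method: the Lewis acid binds one formyl oxygen of 3 (with a ketal methoxy group as second donor, as the ester carbonyl is in a glyoxylate), isobutene adds through a six-membered carbonyl-ene transition state to give 5 (bond C2–C3), and the methallyl unit so created, which still holds one methyl group, at once undergoes a second, intramolecular carbonyl-ene reaction with the other formyl group (bond C6–C5), leaving the alkene exocyclic at C1. The closest known reaction types are the glyoxylate-ene reaction of isobutene under the (R)-BINOL/TiCl2(OiPr)2 catalyst, its two-directional version with two glyoxylate molecules, and the type 2 (2,4) carbonyl-ene cyclisation of 5-methylhex-5-enals and of α-alkoxy aldehydes; the new element is their merger into a (3+3) annulation of a 1,3-dialdehyde. The ring closes in the 6-(2,4) mode, 6-exo-trig at the carbonyl group with both alkene carbons in the ring, through a chair–chair array shaped like bicyclo[3.3.1]nonane, in which the carbonyl oxygen stands axial so that it can reach a hydrogen of the methyl group. C3 is set by the catalyst, which should give the (R)-carbinol as it gives (R)-α-hydroxy esters from glyoxylates; C5 is set by the same facial preference of the catalyst and, in the same sense, by the substrate, because the C3 carbinol group sits equatorial while the new C–O bond is axial, which means trans and therefore (R,R). The step needs ring closure to outrun a second intermolecular ene reaction (secured by proximity, dilution and about one equivalent of isobutene), hydrogen transfer from the methyl group and not from C2 (secured by the closed transition state), and absence of enolisation or β-elimination (secured by the quaternary ketal carbon C4). Material with the wrong configuration at C3 is mismatched in the second event and should be drained into the meso cis-diol, which chromatography removes, so the enantiomeric purity of 6 should rise above that of the first event.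

Step 4
Reactants: 7 3,4,5-tris(benzyloxy)benzoic acid
Product: 8 3,4,5-tris(benzyloxy)benzoyl chloride
Conditions: (COCl)2, DMF (cat.), CH2Cl2, 0 °C to rt
Reagents that add atoms: oxalyl chloride O=C(Cl)C(=O)Cl
Why: Acid chloride formation through the catalytic chloroiminium (Vilsmeier-type) species, to which benzyl aryl ethers are inert.

Step 5
Reactants: 6 (1R,3R)-2,2-dimethoxy-5-methylidenecyclohexane-1,3-diol; 8 3,4,5-tris(benzyloxy)benzoyl chloride (2.4 equiv)
Product: 9 (1R,3R)-2,2-dimethoxy-5-methylidenecyclohexane-1,3-diyl bis[3,4,5-tris(benzyloxy)benzoate]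
Conditions: Et3N, DMAP, CH2Cl2, 0 °C to reflux
Reagents that add atoms: none
Why: DMAP-catalysed acylation of two symmetry-equivalent secondary carbinols, which needs no selectivity, touches no stereocentre and installs two of the three final ester groups.

Step 6
Reactants: 9 bis-ester alkene
Product: 10 (1R,3R)-5-hydroxy-5-(hydroxymethyl)-2,2-dimethoxycyclohexane-1,3-diyl bis[3,4,5-tris(benzyloxy)benzoate]
Conditions: OsO4 (2 mol %), NMO, THF/t-BuOH/H2O, rt
Reagents that add atoms: N-methylmorpholine N-oxide C[N+]1([O-])CCOCC1 (oxygen passed on through OsO4); water O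
Why: Catalytic OsO4 syn-dihydroxylation of a 1,1-disubstituted alkene whose two faces are homotopic, because the twofold axis of 9 runs along C7=C1 and C4, so only one diol can form and C1 is not yet a stereocentre.

Step 7
Reactants: 10 diol
Product: 12 (3R,5R)-1-hydroxy-4,4-dimethoxy-3,5-bis{[3,4,5-tris(benzyloxy)benzoyl]oxy}cyclohexane-1-carboxylic acid, via alpha-hydroxy aldehyde 11 (not isolated)
Conditions: TEMPO (20 mol %), PhI(OAc)2 (2.5 equiv), CH2Cl2/H2O, rt
Reagents that add atoms: water O
Why: Oxoammonium (TEMPO) oxidation takes the primary alcohol through the aldehyde hydrate to the acid, while the tertiary carbinol cannot be oxidised and the ketal, esters and benzyl ethers are inert.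

Step 8
Reactants: 12 hydroxy acid
Product: 13 benzyl (3R,5R)-1-hydroxy-4,4-dimethoxy-3,5-bis{[3,4,5-tris(benzyloxy)benzoyl]oxy}cyclohexane-1-carboxylate
Conditions: BnBr, KHCO3, DMF, rt
Reagents that add atoms: benzyl bromide BrCc1ccccc1
Why: SN2 O-alkylation of the carboxylate masks the acid for the later acylation with a group that leaves in the final hydrogenolysis.

Step 9
Reactants: 13 ketal benzyl ester
Product: 14 benzyl (3R,5R)-1-hydroxy-4-oxo-3,5-bis{[3,4,5-tris(benzyloxy)benzoyl]oxy}cyclohexane-1-carboxylate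
Conditions: TFA/H2O (9:1), CH2Cl2, 0 °C to rt
Reagents that add atoms: water O
Why: Acid-catalysed ketal hydrolysis, placed after the alkene has been consumed so that no acid-induced alkene migration can occur, under conditions that esters, benzyl ethers and the α-centres should survive.

Step 10
Reactants: 14 ketone
Product: 15 benzyl 3,5-bis-O-[3,4,5-tris(benzyloxy)benzoyl]quinate ((3R,5R); 1-OH, O3 and 4-OH on one face, O5 and C7 on the other)
Conditions: NaBH4, CeCl3·7H2O, THF/MeOH, −78 °C
Reagents that add atoms: none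
Why: Luche reduction of a ketone that should populate the chair with CO2Bn and the C5 ester equatorial and with 1-OH and the C3 ester axial, so hydride enters axially, anti to the axial C3–O bond, and gives the equatorial C4 alcohol cis to O3 and 1-OH, which makes C1 and C4 stereogenic together in the quinic acid relation; acyl migration among O3, O4 and O5 would be harmless because step 11 fills whichever position is free.

Step 11
Reactants: 15 alcohol; 8 3,4,5-tris(benzyloxy)benzoyl chloride (1.5 equiv)
Product: 16 benzyl 3,4,5-tris-O-[3,4,5-tris(benzyloxy)benzoyl]quinate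
Conditions: Et3N, DMAP, CH2Cl2, 0 °C to rt
Reagents that add atoms: none
Why: DMAP-catalysed acylation selects the secondary C4 hydroxyl over the tertiary C1 hydroxyl, which is hindered and deactivated by the geminal ester.

Step 12
Reactants: 16 perbenzylated ester
Product: 17 3,4,5-tri-O-galloylquinic acid (target)
Conditions: H2 (1 atm), 10% Pd/C, THF/MeOH, rt
Reagents that add atoms: none
Why: Catalytic hydrogenolysis cleaves nine benzyl aryl ethers and the benzyl ester in one operation and leaves the aryl esters and all stereocentres untouched.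

Compound list
1 | 1,3-dihydroxyacetone dimer (2,5-bis(hydroxymethyl)-1,4-dioxane-2,5-diol) | OCC1(O)COC(O)(CO)CO1 | starting material
2 | 2,2-dimethoxypropane-1,3-diol | OCC(OC)(OC)CO | intermediate
3 | 2,2-dimethoxypropanedial | O=CC(OC)(OC)C=O | intermediate
4 | isobutene (2-methylpropene) | CC(C)=C | starting material
5 | (3R)-3-hydroxy-2,2-dimethoxy-5-methylhex-5-enal (not isolated) | C=C(C)C[C@@H](O)C(OC)(OC)C=O | intermediate
6 | (1R,3R)-2,2-dimethoxy-5-methylidenecyclohexane-1,3-diol (trans-diol) | O[C@@H]1CC(=C)C[C@@H](O)C1(OC)OC | intermediate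
7 | 3,4,5-tris(benzyloxy)benzoic acid | OC(=O)c1cc(OCc2ccccc2)c(OCc2ccccc2)c(OCc2ccccc2)c1 | starting material
8 | 3,4,5-tris(benzyloxy)benzoyl chloride | ClC(=O)c1cc(OCc2ccccc2)c(OCc2ccccc2)c(OCc2ccccc2)c1 | intermediate
9 | (1R,3R)-2,2-dimethoxy-5-methylidenecyclohexane-1,3-diyl bis[3,4,5-tris(benzyloxy)benzoate] | O=C(O[C@@H]1CC(=C)C[C@@H](OC(=O)c2cc(OCc3ccccc3)c(OCc3ccccc3)c(OCc3ccccc3)c2)C1(OC)OC)c1cc(OCc2ccccc2)c(OCc2ccccc2)c(OCc2ccccc2)c1 | intermediate
10 | (1R,3R)-5-hydroxy-5-(hydroxymethyl)-2,2-dimethoxycyclohexane-1,3-diyl bis[3,4,5-tris(benzyloxy)benzoate] | O=C(O[C@@H]1CC(O)(CO)C[C@@H](OC(=O)c2cc(OCc3ccccc3)c(OCc3ccccc3)c(OCc3ccccc3)c2)C1(OC)OC)c1cc(OCc2ccccc2)c(OCc2ccccc2)c(OCc2ccccc2)c1 | intermediate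
11 | (1R,3R)-5-formyl-5-hydroxy-2,2-dimethoxycyclohexane-1,3-diyl bis[3,4,5-tris(benzyloxy)benzoate] (not isolated) | O=C(O[C@@H]1CC(O)(C=O)C[C@@H](OC(=O)c2cc(OCc3ccccc3)c(OCc3ccccc3)c(OCc3ccccc3)c2)C1(OC)OC)c1cc(OCc2ccccc2)c(OCc2ccccc2)c(OCc2ccccc2)c1 | intermediate
12 | (3R,5R)-1-hydroxy-4,4-dimethoxy-3,5-bis{[3,4,5-tris(benzyloxy)benzoyl]oxy}cyclohexane-1-carboxylic acid | O=C(O[C@@H]1CC(O)(C(=O)O)C[C@@H](OC(=O)c2cc(OCc3ccccc3)c(OCc3ccccc3)c(OCc3ccccc3)c2)C1(OC)OC)c1cc(OCc2ccccc2)c(OCc2ccccc2)c(OCc2ccccc2)c1 | intermediate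
13 | benzyl (3R,5R)-1-hydroxy-4,4-dimethoxy-3,5-bis{[3,4,5-tris(benzyloxy)benzoyl]oxy}cyclohexane-1-carboxylate | O=C(O[C@@H]1CC(O)(C(=O)OCc2ccccc2)C[C@@H](OC(=O)c2cc(OCc3ccccc3)c(OCc3ccccc3)c(OCc3ccccc3)c2)C1(OC)OC)c1cc(OCc2ccccc2)c(OCc2ccccc2)c(OCc2ccccc2)c1 | intermediate
14 | benzyl (3R,5R)-1-hydroxy-4-oxo-3,5-bis{[3,4,5-tris(benzyloxy)benzoyl]oxy}cyclohexane-1-carboxylate | O=C(O[C@@H]1CC(O)(C(=O)OCc2ccccc2)C[C@@H](OC(=O)c2cc(OCc3ccccc3)c(OCc3ccccc3)c(OCc3ccccc3)c2)C1=O)c1cc(OCc2ccccc2)c(OCc2ccccc2)c(OCc2ccccc2)c1 | intermediate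
15 | benzyl 3,5-bis-O-[3,4,5-tris(benzyloxy)benzoyl]quinate | O=C(O[C@@H]1C[C@](O)(C(=O)OCc2ccccc2)C[C@@H](OC(=O)c2cc(OCc3ccccc3)c(OCc3ccccc3)c(OCc3ccccc3)c2)[C@H]1O)c1cc(OCc2ccccc2)c(OCc2ccccc2)c(OCc2ccccc2)c1 | intermediate
16 | benzyl 3,4,5-tris-O-[3,4,5-tris(benzyloxy)benzoyl]quinate | O=C(O[C@@H]1C[C@](O)(C(=O)OCc2ccccc2)C[C@@H](OC(=O)c2cc(OCc3ccccc3)c(OCc3ccccc3)c(OCc3ccccc3)c2)[C@H]1OC(=O)c1cc(OCc2ccccc2)c(OCc2ccccc2)c(OCc2ccccc2)c1)c1cc(OCc2ccccc2)c(OCc2ccccc2)c(OCc2ccccc2)c1 | intermediate
17 | 3,4,5-tri-O-galloylquinic acid | O=C(O[C@@H]1C[C@](O)(C(=O)O)C[C@@H](OC(=O)c2cc(O)c(O)c(O)c2)[C@H]1OC(=O)c1cc(O)c(O)c(O)c1)c1cc(O)c(O)c(O)c1 | target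

Total step count: 12. Longest linear sequence: 11 (steps 1 to 3 and 5 to 12; step 4 is a one-step side branch).

Steps most likely to fail

1. Step 3 (Proposed new method).
- **What may go wrong:** The first, intermolecular ene reaction may be too slow for an aldehyde that is not a glyoxylate, so that oligomerisation of the dialdehyde or of isobutene takes over. Binding of the first carbinol to titanium could also deliver the Lewis acid to the second formyl group in a chelate and erode the trans selectivity.
- **Fallback:** It uses known chemistry, forms the two bonds one after the other, sets out from 2 and comes back at 6. Diol 2 is monosilylated (NaH, TBSCl, THF) to 3-[(tert-butyldimethylsilyl)oxy]-2,2-dimethoxypropan-1-ol F1, and Swern oxidation gives the aldehyde F2. Asymmetric methallylboration forms C2–C3 and should give the (R)-homoallylic alcohol F3; the reagent is B-methallyldiisopinocampheylborane, made from (+)-B-methoxydiisopinocampheylborane (derived from (−)-α-pinene) and methallylmagnesium chloride, used in Et2O at −78 °C and followed by NaOH/H2O2. TBSOTf/2,6-lutidine gives the bis-silyl ether F4, HF·pyridine frees the primary alcohol F5, and Dess–Martin periodinane gives the aldehyde F6. Me2AlCl (CH2Cl2, −78 °C) then closes C6–C5 in a type 2 carbonyl-ene cyclisation, with the silyloxy group equatorial and the carbonyl oxygen axial, to the trans mono-silyl ether F7. TBAF releases 6.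

2. Step 10.
- **What may go wrong:** Hydride addition may show poor facial selectivity if the ring-flipped chair or a twist-boat takes part. Base-induced epimerisation next to the ketone is a second risk.
- **Fallback:** It sets out from 14 and comes back at 15, and it makes the route stereoconvergent by SN2 inversion instead of relying on facial control. The reduction is run without regard to selectivity and the epimers are separated. The 4-epi alcohol F8 is converted with Tf2O/pyridine (CH2Cl2, −20 °C) into the triflate F9. Bu4NNO2 (toluene, 50 °C) displaces the triflate with inversion in a Lattrell–Dax inversion, favoured by the neighbouring equatorial C5 ester, to give the nitrite ester F10, which hydrolyses on work-up to 15.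

3. Step 9.
- **What may go wrong:** Ionisation of a ketal flanked by two electron-poor acyloxy groups may be sluggish. Forcing acid would then cause loss of benzyl groups, acyl migration or epimerisation.
- **Fallback:** It sets out from 6 and comes back at 14, and it moves the unmasking to the stage where the ketal is flanked by free carbinols. Diol 6 is hydrolysed with Amberlyst-15 in wet acetone at rt, which is mild enough for the exocyclic alkene, to the dihydroxy ketone F11. Acylation with 8 (Et3N, DMAP) gives the keto bis-ester F12. OsO4/NMO gives the diol F13, the alkene faces still being homotopic. TEMPO/PhI(OAc)2 carries F13 through the aldehyde F14 to the acid F15. Neutral esterification with O-benzyl-N,N'-diisopropylisourea, which avoids base next to the ketone, gives 14.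

Further compounds
F1 | step 3 | 3-[(tert-butyldimethylsilyl)oxy]-2,2-dimethoxypropan-1-ol | OCC(OC)(OC)CO[Si](C)(C)C(C)(C)C
F2 | step 3 | 3-[(tert-butyldimethylsilyl)oxy]-2,2-dimethoxypropanal | O=CC(OC)(OC)CO[Si](C)(C)C(C)(C)C
F3 | step 3 | (3R)-1-[(tert-butyldimethylsilyl)oxy]-2,2-dimethoxy-5-methylhex-5-en-3-ol | C=C(C)C[C@@H](O)C(OC)(OC)CO[Si](C)(C)C(C)(C)C
F4 | step 3 | (3R)-1,3-bis[(tert-butyldimethylsilyl)oxy]-2,2-dimethoxy-5-methylhex-5-ene | C=C(C)C[C@@H](O[Si](C)(C)C(C)(C)C)C(OC)(OC)CO[Si](C)(C)C(C)(C)C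
F5 | step 3 | (3R)-3-[(tert-butyldimethylsilyl)oxy]-2,2-dimethoxy-5-methylhex-5-en-1-ol | C=C(C)C[C@@H](O[Si](C)(C)C(C)(C)C)C(OC)(OC)CO
F6 | step 3 | (3R)-3-[(tert-butyldimethylsilyl)oxy]-2,2-dimethoxy-5-methylhex-5-enal | C=C(C)C[C@@H](O[Si](C)(C)C(C)(C)C)C(OC)(OC)C=O
F7 | step 3 | (1R,3R)-3-[(tert-butyldimethylsilyl)oxy]-2,2-dimethoxy-5-methylidenecyclohexan-1-ol | O[C@@H]1CC(=C)C[C@@H](O[Si](C)(C)C(C)(C)C)C1(OC)OC
F8 | step 10 | benzyl 3,5-bis-O-[3,4,5-tris(benzyloxy)benzoyl]-4-epi-quinate (4-OH trans to 1-OH and O3) | O=C(O[C@@H]1C[C@](O)(C(=O)OCc2ccccc2)C[C@@H](OC(=O)c2cc(OCc3ccccc3)c(OCc3ccccc3)c(OCc3ccccc3)c2)[C@@H]1O)c1cc(OCc2ccccc2)c(OCc2ccccc2)c(OCc2ccccc2)c1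
F9 | step 10 | 4-O-trifluoromethanesulfonate of F8 | O=C(O[C@@H]1C[C@](O)(C(=O)OCc2ccccc2)C[C@@H](OC(=O)c2cc(OCc3ccccc3)c(OCc3ccccc3)c(OCc3ccccc3)c2)[C@@H]1OS(=O)(=O)C(F)(F)F)c1cc(OCc2ccccc2)c(OCc2ccccc2)c(OCc2ccccc2)c1
F10 | step 10 | 4-O-nitrite ester of 15 (quinic acid configuration) | O=C(O[C@@H]1C[C@](O)(C(=O)OCc2ccccc2)C[C@@H](OC(=O)c2cc(OCc3ccccc3)c(OCc3ccccc3)c(OCc3ccccc3)c2)[C@H]1ON=O)c1cc(OCc2ccccc2)c(OCc2ccccc2)c(OCc2ccccc2)c1
F11 | step 9 | (2R,6R)-2,6-dihydroxy-4-methylidenecyclohexan-1-one | O[C@@H]1CC(=C)C[C@@H](O)C1=O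
F12 | step 9 | (1R,3R)-5-methylidene-2-oxocyclohexane-1,3-diyl bis[3,4,5-tris(benzyloxy)benzoate] | O=C(O[C@@H]1CC(=C)C[C@@H](OC(=O)c2cc(OCc3ccccc3)c(OCc3ccccc3)c(OCc3ccccc3)c2)C1=O)c1cc(OCc2ccccc2)c(OCc2ccccc2)c(OCc2ccccc2)c1
F13 | step 9 | (1R,3R)-5-hydroxy-5-(hydroxymethyl)-2-oxocyclohexane-1,3-diyl bis[3,4,5-tris(benzyloxy)benzoate] | O=C(O[C@@H]1CC(O)(CO)C[C@@H](OC(=O)c2cc(OCc3ccccc3)c(OCc3ccccc3)c(OCc3ccccc3)c2)C1=O)c1cc(OCc2ccccc2)c(OCc2ccccc2)c(OCc2ccccc2)c1
F14 | step 9 | (1R,3R)-5-formyl-5-hydroxy-2-oxocyclohexane-1,3-diyl bis[3,4,5-tris(benzyloxy)benzoate] | O=C(O[C@@H]1CC(O)(C=O)C[C@@H](OC(=O)c2cc(OCc3ccccc3)c(OCc3ccccc3)c(OCc3ccccc3)c2)C1=O)c1cc(OCc2ccccc2)c(OCc2ccccc2)c(OCc2ccccc2)c1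
F15 | step 9 | (3R,5R)-1-hydroxy-4-oxo-3,5-bis{[3,4,5-tris(benzyloxy)benzoyl]oxy}cyclohexane-1-carboxylic acid | O=C(O[C@@H]1CC(O)(C(=O)O)C[C@@H](OC(=O)c2cc(OCc3ccccc3)c(OCc3ccccc3)c(OCc3ccccc3)c2)C1=O)c1cc(OCc2ccccc2)c(OCc2ccccc2)c(OCc2ccccc2)c1
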